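## Retrosynthetic overview

1. Kazinol B ⇒ its bis-MOM ether; the flavan pyran ring is closed last by intramolecular Pd aryl etherification (O1–C8a bond) of an (S)-benzylic alcohol carrying a 2-bromoaryl group, so the stereocentre is not touched.
2. (S)-Alcohol ⇒ CBS reduction of the saturated ketone ⇒ Cu–H conjugate reduction of the enone from Claisen–Schmidt condensation of a B-ring methyl ketone with 2-bromo-4-(MOM-oxy)benzaldehyde.
3. B-ring ketone (6-acetyl-8-hydroxy-7-prenyl-2,2-dimethylchromene) ⇒ cross-metathesis of the 7-allyl compound ⇒ one-pot propargyl-Claisen/6π (chromene) plus allyl-Claisen of the bis-ether of 3,4-dihydroxyacetophenone.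
4. Ring order: both benzene rings are purchased; the 2H-chromene ring is formed first (step 3) and the flavan dihydropyran ring last (step 10).

Assumption: the target is the (2S)-flavan encoded by the SMILES; purchased reagents that contribute atoms are numbered, while catalysts, bases and solvents are not.

## Route

**Step 1**
Reactants: 1 (3,4-dihydroxyacetophenone); 2 (3-chloro-3-methylbut-1-yne)
Product: 3, 1-[3-hydroxy-4-(2-methylbut-3-yn-2-yloxy)phenyl]ethanone
Conditions: 2 (1.3 equiv), DBU (1.1 equiv), CuCl2·2H2O (1 mol%), MeCN, 0 °C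
Reagents that add atoms: 3-chloro-3-methylbut-1-yne, C#CC(C)(C)Cl
Why: Cu-catalysed propargylic O-alkylation; with about one equivalent of base only the more acidic 4-OH (para to the acetyl) is ionised and alkylated.

**Step 2**
Reactants: 3; 4 (allyl bromide)
Product: 5, 1-[3-(allyloxy)-4-(2-methylbut-3-yn-2-yloxy)phenyl]ethanone
Conditions: allyl bromide, K2CO3, DMF, rt
Reagents that add atoms: allyl bromide, C=CCBr
Why: Williamson etherification of the remaining phenol, kept at rt so the propargyl ether does not react.

**Step 3**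
Reactants: 5
Product: 6, 1-(7-allyl-8-hydroxy-2,2-dimethyl-2H-chromen-6-yl)ethanone
Conditions: PhNEt2, 140 °C then 195 °C, sealed tube, Ar
Reagents that add atoms: none
Why: Aryl propargyl Claisen/[1,5]-H shift/oxa-6π electrocyclisation forms the chromene at the only free position ortho to O-4, and the aromatic allyl Claisen delivers allyl to the only free position ortho to O-3 (between OH and acetyl).

**Step 4**
Reactants: 6; 7 (2-methyl-2-butene)
Product: 8, 1-[8-hydroxy-2,2-dimethyl-7-(3-methylbut-2-en-1-yl)-2H-chromen-6-yl]ethanone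
Conditions: Grubbs II (5 mol%), 2-methyl-2-butene (excess), CH2Cl2, 40 °C, sealed
Reagents that add atoms: 2-methyl-2-butene, CC=C(C)C
Why: Olefin cross-metathesis converts the terminal allyl group to prenyl, while the hindered cis-disubstituted chromene alkene in an unstrained ring does not react.

**Step 5**
Reactants: 8; 9 (chloromethyl methyl ether)
Product: 10, 1-[8-(methoxymethoxy)-2,2-dimethyl-7-(3-methylbut-2-en-1-yl)-2H-chromen-6-yl]ethanone
Conditions: MOMCl, i-Pr2NEt, cat. DMAP, CH2Cl2, 0 → 40 °C
Reagents that add atoms: MOMCl, COCCl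
Why: Acetal protection of the phenol, which would otherwise compete as a nucleophile in the Pd C–O coupling (step 10).

**Step 6**
Reactants: 11 (2-bromo-4-hydroxybenzaldehyde); 9 (chloromethyl methyl ether)
Product: 12, 2-bromo-4-(methoxymethoxy)benzaldehyde
Conditions: MOMCl, i-Pr2NEt, CH2Cl2, 0 °C → rt
Reagents that add atoms: MOMCl, COCCl
Why: MOM protection of the future 7-OH; the ortho bromide serves as the masked flavan oxygen position, so no second phenol protecting group is needed.

**Step 7**
Reactants: 10; 12
Product: 13, (E)-3-[2-bromo-4-(methoxymethoxy)phenyl]-1-[8-(methoxymethoxy)-2,2-dimethyl-7-(3-methylbut-2-en-1-yl)-2H-chromen-6-yl]prop-2-en-1-one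
Conditions: KOH (aq), EtOH, rt
Reagents that add atoms: none (only 10 and 12)
Why: Claisen–Schmidt aldol condensation of the methyl ketone with a non-enolisable aldehyde gives the E-enone; MOM ethers, the aryl bromide and both alkenes are base-stable.

**Step 8**
Reactants: 13
Product: 14, 3-[2-bromo-4-(methoxymethoxy)phenyl]-1-[8-(methoxymethoxy)-2,2-dimethyl-7-(3-methylbut-2-en-1-yl)-2H-chromen-6-yl]propan-1-one
Conditions: [(Ph3P)CuH]6 (5 mol%), PhSiH3, toluene, rt; then TBAF/aq. NH4Cl work-up
Reagents that add atoms: none
Why: Stryker-type Cu–H conjugate reduction is selective for the enone C=C and leaves the prenyl and chromene alkenes and the aryl bromide untouched, unlike catalytic hydrogenation.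

**Step 9**
Reactants: 14
Product: 15, (1S)-3-[2-bromo-4-(methoxymethoxy)phenyl]-1-[8-(methoxymethoxy)-2,2-dimethyl-7-(3-methylbut-2-en-1-yl)-2H-chromen-6-yl]propan-1-ol
Conditions: (R)-Me-CBS (20 mol%), catecholborane (1.8 equiv), toluene, −78 °C
Reagents that add atoms: none
Why: Corey–Bakshi–Shibata reduction with aryl as the large group, where the (R)-oxazaborolidine gives the (S)-carbinol (as for acetophenone to (S)-1-phenylethanol), and catecholborane at −78 °C does not hydroborate the alkenes.

**Step 10**
Reactants: 15
Product: 16, (2S)-7-(methoxymethoxy)-2-[8-(methoxymethoxy)-2,2-dimethyl-7-(3-methylbut-2-en-1-yl)-2H-chromen-6-yl]chromane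
Conditions: Pd(OAc)2 (5 mol%), 2-(di-tert-butylphosphino)-1,1′-binaphthyl (6 mol%), Cs2CO3, toluene, 70 °C
Reagents that add atoms: none
Why: Intramolecular Buchwald–Hartwig C–O coupling forms the aryl C–O bond, so the carbinol C–O bond is never broken and the (S) configuration is carried over with retention to C2.

**Step 11**
Reactants: 16
Product: 17, Kazinol B, (2S)-2-[8-hydroxy-2,2-dimethyl-7-(3-methylbut-2-en-1-yl)-2H-chromen-6-yl]chroman-7-ol
Conditions: 3 M aq. HCl, MeOH/THF, rt → 40 °C, stopped at full conversion
Reagents that add atoms: none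
Why: Mild acid hydrolysis of the two aryl MOM acetals, under conditions too weak to protonate the prenyl or chromene alkenes or to ionise the C2–O bond.

## Compound list

1 | 3,4-dihydroxyacetophenone | CC(=O)c1ccc(O)c(O)c1 | starting material
2 | 3-chloro-3-methylbut-1-yne | C#CC(C)(C)Cl | starting material
3 | 1-[3-hydroxy-4-(2-methylbut-3-yn-2-yloxy)phenyl]ethanone | CC(=O)c1ccc(OC(C)(C)C#C)c(O)c1 | intermediate
4 | allyl bromide | C=CCBr | starting material
5 | 1-[3-(allyloxy)-4-(2-methylbut-3-yn-2-yloxy)phenyl]ethanone | CC(=O)c1ccc(OC(C)(C)C#C)c(OCC=C)c1 | intermediate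
6 | 1-(7-allyl-8-hydroxy-2,2-dimethyl-2H-chromen-6-yl)ethanone | CC(=O)c1cc2c(c(O)c1CC=C)OC(C)(C)C=C2 | intermediate
7 | 2-methyl-2-butene | CC=C(C)C | starting material
8 | 1-[8-hydroxy-2,2-dimethyl-7-(3-methylbut-2-en-1-yl)-2H-chromen-6-yl]ethanone | CC(=O)c1cc2c(c(O)c1CC=C(C)C)OC(C)(C)C=C2 | intermediate
9 | chloromethyl methyl ether (MOMCl) | COCCl | starting material
10 | 1-[8-(methoxymethoxy)-2,2-dimethyl-7-(3-methylbut-2-en-1-yl)-2H-chromen-6-yl]ethanone | CC(=O)c1cc2c(c(OCOC)c1CC=C(C)C)OC(C)(C)C=C2 | intermediate
11 | 2-bromo-4-hydroxybenzaldehyde | O=Cc1ccc(O)cc1Br | starting material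
12 | 2-bromo-4-(methoxymethoxy)benzaldehyde | COCOc1ccc(C=O)c(Br)c1 | intermediate
13 | (E)-enone (retro-chalcone) | O=C(/C=C/c1ccc(OCOC)cc1Br)c1cc2c(c(OCOC)c1CC=C(C)C)OC(C)(C)C=C2 | intermediate
14 | saturated ketone | O=C(CCc1ccc(OCOC)cc1Br)c1cc2c(c(OCOC)c1CC=C(C)C)OC(C)(C)C=C2 | intermediate
15 | (1S)-alcohol | O[C@@H](CCc1ccc(OCOC)cc1Br)c1cc2c(c(OCOC)c1CC=C(C)C)OC(C)(C)C=C2 | intermediate
16 | (2S)-bis-MOM kazinol B | CC(C)=CCc1c([C@@H]2CCc3ccc(OCOC)cc3O2)cc2c(c1OCOC)OC(C)(C)C=C2 | intermediate
17 | Kazinol B | CC(C)=CCc1c([C@@H]2CCc3ccc(O)cc3O2)cc2c(c1O)OC(C)(C)C=C2 | target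

## Summary

Total steps: 11. Longest linear sequence: 10 (steps 1–5, then 7–11; step 6 is the one-step side branch).

Three steps most likely to fail, each with a fallback:

1. **Step 3 (tandem propargyl/allyl Claisen at up to 195 °C into a crowded position).** Fallback: heat 3 alone (xylene, 140 °C) to the 8-hydroxychromene, O-alkylate again with 2, semi-hydrogenate (Lindlar) to the 1,1-dimethylallyl ether, and run its Claisen at about 120 °C. This delivers the prenyl group directly and removes both the high-temperature allyl Claisen and the metathesis.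

2. **Step 10 (Pd C–O coupling of a hindered secondary benzylic alkoxide, with β-hydride elimination to the ketone as the competing path).** Fallback: close the ring through the other C–O bond. Condense 10 with 2-hydroxy-4-(methoxymethoxy)benzaldehyde, reduce as before but with (S)-Me-CBS to the (R)-alcohol, and cyclise by Mitsunobu reaction (PPh3, DIAD, THF, 0 °C) with inversion to the (2S)-flavan.

3. **Step 11 (acidic MOM removal next to an o-prenylphenol, a chromene and an electron-rich 2-arylchroman).** Fallback: change the protecting-group plan to allyl ethers (allyl bromide in steps 5 and 6). Close the ring with Cu catalysis (CuI, Me4-phenanthroline, Cs2CO3) instead of Pd, and unmask at the end with Pd(PPh3)4/K2CO3/MeOH, so that no acid is used at any stage.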